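**Retrosynthetic overview**

1. Numbering (labdane type): ring A = C1–C5 and C10 (C3 is CHBr, C4 is CMe2). Ring B = C5–C10; C8 carries the vinyl group C14=C15 and methyl C17, C9 carries the chain C11–C12–C13(=O)–C16, and C10 carries methyl C20. β is the face of the C10 methyl.
2. The strategy rests on the contiguous triad C8–C9–C10 of ring B: H9 is cis to the C10 methyl and the C9 chain is trans to the C8 vinyl group. This is the pattern of an endo [4+2] adduct, so ring B is cut at C7–C8 and C9–C10.
3. Target ⇐ Wittig (C14=C15) and Horner–Wadsworth–Emmons (C11=C12) on a formyl ester cycloadduct ⇐ (S)-4-bromo-1,3,3-trimethyl-2-vinylcyclohexene + ethyl (E)-2-methyl-4-oxobut-2-enoate.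
4. Ring order: ring A first (stereospecific bromonium cyclization of geranyl acetate, C3 taken from a Shi epoxidation), ring B second (Diels–Alder), C5 last (radical hydrogenation to the trans ring fusion).

Key step: step 9

Assumption: the proton loss that ends step 3 is taken to give mainly the endocyclic trisubstituted alkene drawn for 4; its exocyclic and tetrasubstituted isomers would be carried along, since all of them converge on 7 in step 5.

**Route**

Step 1
Reactants: 1 geranyl acetate
Product: 2 (2E)-5-[(2R)-3,3-dimethyloxiran-2-yl]-3-methylpent-2-en-1-yl acetate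
Conditions: D-fructose-derived ketone catalyst (Shi epoxidation, 30 mol%), Oxone (2KHSO5·KHSO4·K2SO4), K2CO3, n-Bu4NHSO4, MeCN/CH2(OMe)2/aq. Na2B4O7, 0 °C
Reagents that add atoms: potassium peroxymonosulfate (Oxone), [K+].[O-]S(=O)(=O)OO
Why: Shi asymmetric epoxidation, in which the chiral dioxirane attacks the electron-rich 6,7-alkene (the 2,3-alkene is deactivated by the allylic acetate) through the spiro transition state and should set C6 as R.

Step 2
Reactants: 2 (R)-6,7-epoxygeranyl acetate
Product: 3 (2E,6S)-6,7-dibromo-3,7-dimethyloct-2-en-1-yl acetate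
Conditions: Ph3PBr2, CH2Cl2, 0 °C → rt
Reagents that add atoms: dibromotriphenylphosphorane, BrP(Br)(c1ccccc1)(c1ccccc1)c1ccccc1
Why: Deoxygenative dibromination of an epoxide with a dihalophosphorane, in which bromide opens the phosphorus-activated epoxide at the tertiary C7 and the C6–O–P bond is then displaced with inversion, so the (6R)-epoxide should give the (6S)-bromide while C7 is not stereogenic.

Step 3
Reactants: 3 (6S)-dibromide
Product: 4 [(1R,5S)-5-bromo-2,6,6-trimethylcyclohex-2-en-1-yl]methyl acetate
Conditions: (CF3)2CHOH, NaHCO3, 0 °C → rt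
Reagents that add atoms: none
Why: Solvolytic bromonium polyene cyclization (a reaction type known for enantioenriched vicinal bromochlorides of polyenes), in which ionization of the tertiary C–Br bond with participation of the neighbouring bromine gives the bromonium ion, the 2,3-alkene opens it at the tertiary carbon through a chair with Br and CH2OAc equatorial, and proton loss follows, so the C–Br configuration is retained and the ring CH centre follows from the E alkene.

Step 4
Reactants: 4 bromocyclized acetate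
Product: 5 [(1R,5S)-5-bromo-2,6,6-trimethylcyclohex-2-en-1-yl]methanol
Conditions: K2CO3 (cat.), MeOH, rt
Reagents that add atoms: none
Why: Base-catalysed transesterification frees the primary alcohol, and the cis-1,3 relation of CH2OH and Br rules out intramolecular displacement of the bromide.

Step 5
Reactants: 5 bromo alcohol
Product: 7 (5S)-5-bromo-2,6,6-trimethylcyclohex-1-ene-1-carbaldehyde, via unconjugated aldehyde 6 (not isolated)
Conditions: n-Pr4N[RuO4] (5 mol%), NMO, 4 Å MS, CH2Cl2, rt; then DBU (0.3 equiv), rt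
Reagents that add atoms: none
Why: Ley–Griffith oxidation gives the β,γ-unsaturated aldehyde, and amine-catalysed prototropic isomerization then moves the double bond into conjugation with the formyl group, which removes the ring CH stereocentre and leaves only the C–Br centre.

Step 6
Reactants: 7 bromo enal
Product: 8 (4S)-4-bromo-1,3,3-trimethyl-2-vinylcyclohex-1-ene
Conditions: Ph3PCH3Br, n-BuLi, THF, 0 °C → rt
Reagents that add atoms: methyltriphenylphosphonium bromide, C[P+](c1ccccc1)(c1ccccc1)c1ccccc1.[Br-]
Why: Wittig methylenation of the hindered enal, as known for the parent 2,6,6-trimethylcyclohexenecarbaldehyde, gives the 2-vinylcyclohexene, and the hindered secondary bromide should be neither displaced nor eliminated by the preformed ylide at this temperature.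

Step 7
Reactants: 9 2,2-dimethoxyacetaldehyde; 10 ethyl 2-(triphenylphosphoranylidene)propanoate
Product: 11 ethyl (2E)-4,4-dimethoxy-2-methylbut-2-enoate
Conditions: CH2Cl2, rt (aldehyde extracted from its commercial aqueous solution and dried)
Reagents that add atoms: none
Why: Wittig olefination with a stabilized α-methyl ylide, which should give the E trisubstituted enoate.

Step 8
Reactants: 11 acetal ester
Product: 12 ethyl (2E)-2-methyl-4-oxobut-2-enoate
Conditions: 1 M aq. HCl, THF, rt
Reagents that add atoms: water, O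
Why: Acid-catalysed acetal hydrolysis, with the E geometry kept because the E enal is the more stable isomer.

Step 9
Reactants: 8 bromo diene; 12 enal ester
Product: 13 ethyl (1S,2S,6S,8aR)-6-bromo-1-formyl-2,5,5,8a-tetramethyl-1,2,3,5,6,7,8,8a-octahydronaphthalene-2-carboxylate
Conditions: EtAlCl2 (1.1 equiv relative to 12), CH2Cl2, −78 → −20 °C; then 1 M aq. HCl
Reagents that add atoms: none
Why: EtAlCl2 binds the formyl oxygen of 12 and the [4+2] cycloaddition is concerted but asynchronous: the unsubstituted diene terminus C7 bonds ahead to C8, the carbon β to the activated formyl group, and the tetrasubstituted terminus C10 closes on the CH carbon C9. The closest known reaction type is the Lewis acid promoted Diels–Alder reaction of 1,3,3-trimethyl-2-vinylcyclohexene with enals and other activated dienophiles. Ring B is closed by intermolecular cycloaddition, both of its new bonds (C7–C8 and C9–C10) forming in this step and the C5=C6 alkene remaining. C9 and C10 are set by the endo orientation of the aluminium-bound formyl group, which ends cis to the outside ring carbon C1 and trans to the inside C10 methyl (so H9 is cis to that methyl); C8 is set by suprafacial addition to the E dienophile, which keeps the ester trans to the formyl group; the absolute sense comes from the C3 stereocentre, whose equatorial bromide favours the half-chair in which the pseudoaxial C4 methyl covers the β face, so the dienophile adds to the α face. The step needs regioselectivity (secured by formyl activation and by the cost of joining the two fully substituted carbons C8 and C10), endo selectivity (secured by Lewis acid binding to the aldehyde in preference to the ester) and facial selectivity, which rests only on a moderate conformational bias and is the main uncertainty.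

Step 10
Reactants: 13 formyl ester; 14 dimethyl (2-oxopropyl)phosphonate
Product: 15 ethyl (1S,2S,6S,8aR)-6-bromo-2,5,5,8a-tetramethyl-1-[(1E)-3-oxobut-1-en-1-yl]-1,2,3,5,6,7,8,8a-octahydronaphthalene-2-carboxylate
Conditions: NaH, THF, 0 °C; then 13, 0 °C → rt
Reagents that add atoms: none
Why: Horner–Wadsworth–Emmons olefination with the β-ketophosphonate anion gives the E enone, and the C9–H flanked by two quaternary carbons should not epimerize under this weakly basic anion.

Step 11
Reactants: 15 enone
Product: 16 ethyl (1S,2S,6S,8aR)-6-bromo-2,5,5,8a-tetramethyl-1-(3-oxobutyl)-1,2,3,5,6,7,8,8a-octahydronaphthalene-2-carboxylate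
Conditions: H2 (1 atm), RhCl(PPh3)3 (5 mol%), benzene, rt
Reagents that add atoms: none
Why: Homogeneous hydrogenation saturates the unhindered disubstituted enone alkene and leaves the C5=C6 alkene (flanked by two quaternary carbons) and the C–Br bond, and doing this reduction apart from the radical one avoids an electrophilic α-keto radical next to the C5=C6 alkene.

Step 12
Reactants: 16 keto ester with C5=C6
Product: 17 ethyl (1S,2S,4aR,6S,8aR)-6-bromo-2,5,5,8a-tetramethyl-1-(3-oxobutyl)decahydronaphthalene-2-carboxylate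
Conditions: Mn(dpm)3 (10 mol%), PhSiH3, t-BuOOH, i-PrOH, rt
Reagents that add atoms: none
Why: Metal-hydride hydrogen-atom-transfer hydrogenation, in which a hydrogen atom adds to C6 to give the tertiary C5 radical and the second hydrogen should arrive on the α face, anti to the axial C10 and 4β methyl groups, to give the trans ring fusion (C5 R) that this radical hydrogenation normally gives with decalin alkenes.

Step 13
Reactants: 17 trans-fused keto ester
Product: 18 ethyl (1S,2S,4aR,6S,8aR)-6-bromo-2,5,5,8a-tetramethyl-1-[2-(2-methyl-1,3-dioxolan-2-yl)ethyl]decahydronaphthalene-2-carboxylate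
Conditions: ethylene glycol, PPTS (cat.), benzene, reflux (Dean–Stark)
Reagents that add atoms: ethylene glycol, OCCO
Why: Acid-catalysed dioxolane formation masks the methyl ketone for the hydride and ylide steps, while the hindered ester and the bromide are inert.

Step 14
Reactants: 18 ketal ester
Product: 19 {(1S,2S,4aR,6S,8aR)-6-bromo-2,5,5,8a-tetramethyl-1-[2-(2-methyl-1,3-dioxolan-2-yl)ethyl]decahydronaphthalen-2-yl}methanol
Conditions: i-Bu2AlH (3 equiv), CH2Cl2, −78 → 0 °C; aq. KNaC4H4O6
Reagents that add atoms: none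
Why: Aluminium hydride reduction of the hindered ester to the neopentyl alcohol, with a reagent that should neither displace the secondary bromide nor open the dioxolane at low temperature.

Step 15
Reactants: 19 ketal alcohol
Product: 20 (1S,2S,4aR,6S,8aR)-6-bromo-2,5,5,8a-tetramethyl-1-[2-(2-methyl-1,3-dioxolan-2-yl)ethyl]decahydronaphthalene-2-carbaldehyde
Conditions: Dess–Martin periodinane, pyridine, CH2Cl2, rt
Reagents that add atoms: none
Why: Dess–Martin oxidation of the neopentyl primary alcohol gives an aldehyde with no α-hydrogen, so C8 cannot epimerize.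

Step 16
Reactants: 20 ketal aldehyde
Product: 21 2-{2-[(1R,2R,4aR,6S,8aR)-6-bromo-2-ethenyl-2,5,5,8a-tetramethyldecahydronaphthalen-1-yl]ethyl}-2-methyl-1,3-dioxolane
Conditions: Ph3PCH3Br, KOt-Bu, THF, 0 → 40 °C
Reagents that add atoms: methyltriphenylphosphonium bromide, C[P+](c1ccccc1)(c1ccccc1)c1ccccc1.[Br-]
Why: Wittig methylenation of the hindered, non-enolizable aldehyde installs the C14=C15 vinyl group (the change of descriptors at the two ring carbons is a priority change only).

Step 17
Reactants: 21 vinyl ketal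
Product: 22 4-[(1R,2R,4aR,6S,8aR)-6-bromo-2-ethenyl-2,5,5,8a-tetramethyldecahydronaphthalen-1-yl]butan-2-one
Conditions: 1 M aq. HCl, THF, rt
Reagents that add atoms: water, O
Why: Acid-catalysed ketal hydrolysis releases the methyl ketone, and the vinyl group and the bromide tolerate dilute acid.

**Compound list**

1 | geranyl acetate | CC(C)=CCC/C(C)=C/COC(C)=O | starting material
2 | (2E)-5-[(2R)-3,3-dimethyloxiran-2-yl]-3-methylpent-2-en-1-yl acetate | CC(=O)OC/C=C(C)/CC[C@H]1OC1(C)C | intermediate
3 | (2E,6S)-6,7-dibromo-3,7-dimethyloct-2-en-1-yl acetate | CC(=O)OC/C=C(C)/CC[C@H](Br)C(C)(C)Br | intermediate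
4 | [(1R,5S)-5-bromo-2,6,6-trimethylcyclohex-2-en-1-yl]methyl acetate | CC(=O)OC[C@@H]1C(C)=CC[C@H](Br)C1(C)C | intermediate
5 | [(1R,5S)-5-bromo-2,6,6-trimethylcyclohex-2-en-1-yl]methanol | OC[C@@H]1C(C)=CC[C@H](Br)C1(C)C | intermediate
6 | (1R,5S)-5-bromo-2,6,6-trimethylcyclohex-2-ene-1-carbaldehyde | O=C[C@@H]1C(C)=CC[C@H](Br)C1(C)C | intermediate
7 | (5S)-5-bromo-2,6,6-trimethylcyclohex-1-ene-1-carbaldehyde | O=CC1=C(C)CC[C@H](Br)C1(C)C | intermediate
8 | (4S)-4-bromo-1,3,3-trimethyl-2-vinylcyclohex-1-ene | C=CC1=C(C)CC[C@H](Br)C1(C)C | intermediate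
9 | 2,2-dimethoxyacetaldehyde | COC(OC)C=O | starting material
10 | ethyl 2-(triphenylphosphoranylidene)propanoate | CCOC(=O)C(C)=P(c1ccccc1)(c1ccccc1)c1ccccc1 | starting material
11 | ethyl (2E)-4,4-dimethoxy-2-methylbut-2-enoate | CCOC(=O)/C(C)=C/C(OC)OC | intermediate
12 | ethyl (2E)-2-methyl-4-oxobut-2-enoate | CCOC(=O)/C(C)=C/C=O | intermediate
13 | ethyl (1S,2S,6S,8aR)-6-bromo-1-formyl-2,5,5,8a-tetramethyl-1,2,3,5,6,7,8,8a-octahydronaphthalene-2-carboxylate | CCOC(=O)[C@@]1(C)CC=C2C(C)(C)[C@@H](Br)CC[C@]2(C)[C@@H]1C=O | intermediate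
14 | dimethyl (2-oxopropyl)phosphonate | COP(=O)(CC(C)=O)OC | starting material
15 | ethyl (1S,2S,6S,8aR)-6-bromo-2,5,5,8a-tetramethyl-1-[(1E)-3-oxobut-1-en-1-yl]-1,2,3,5,6,7,8,8a-octahydronaphthalene-2-carboxylate | CCOC(=O)[C@@]1(C)CC=C2C(C)(C)[C@@H](Br)CC[C@]2(C)[C@@H]1/C=C/C(C)=O | intermediate
16 | ethyl (1S,2S,6S,8aR)-6-bromo-2,5,5,8a-tetramethyl-1-(3-oxobutyl)-1,2,3,5,6,7,8,8a-octahydronaphthalene-2-carboxylate | CCOC(=O)[C@@]1(C)CC=C2C(C)(C)[C@@H](Br)CC[C@]2(C)[C@@H]1CCC(C)=O | intermediate
17 | ethyl (1S,2S,4aR,6S,8aR)-6-bromo-2,5,5,8a-tetramethyl-1-(3-oxobutyl)decahydronaphthalene-2-carboxylate | CCOC(=O)[C@@]1(C)CC[C@H]2C(C)(C)[C@@H](Br)CC[C@]2(C)[C@@H]1CCC(C)=O | intermediate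
18 | ethyl (1S,2S,4aR,6S,8aR)-6-bromo-2,5,5,8a-tetramethyl-1-[2-(2-methyl-1,3-dioxolan-2-yl)ethyl]decahydronaphthalene-2-carboxylate | CCOC(=O)[C@@]1(C)CC[C@H]2C(C)(C)[C@@H](Br)CC[C@]2(C)[C@@H]1CCC3(C)OCCO3 | intermediate
19 | {(1S,2S,4aR,6S,8aR)-6-bromo-2,5,5,8a-tetramethyl-1-[2-(2-methyl-1,3-dioxolan-2-yl)ethyl]decahydronaphthalen-2-yl}methanol | OC[C@@]1(C)CC[C@H]2C(C)(C)[C@@H](Br)CC[C@]2(C)[C@@H]1CCC3(C)OCCO3 | intermediate
20 | (1S,2S,4aR,6S,8aR)-6-bromo-2,5,5,8a-tetramethyl-1-[2-(2-methyl-1,3-dioxolan-2-yl)ethyl]decahydronaphthalene-2-carbaldehyde | O=C[C@@]1(C)CC[C@H]2C(C)(C)[C@@H](Br)CC[C@]2(C)[C@@H]1CCC3(C)OCCO3 | intermediate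
21 | 2-{2-[(1R,2R,4aR,6S,8aR)-6-bromo-2-ethenyl-2,5,5,8a-tetramethyldecahydronaphthalen-1-yl]ethyl}-2-methyl-1,3-dioxolane | C=C[C@@]1(C)CC[C@H]2C(C)(C)[C@@H](Br)CC[C@]2(C)[C@@H]1CCC3(C)OCCO3 | intermediate
22 | 4-[(1R,2R,4aR,6S,8aR)-6-bromo-2-ethenyl-2,5,5,8a-tetramethyldecahydronaphthalen-1-yl]butan-2-one | C=C[C@@]1(C)CC[C@H]2C(C)(C)[C@@H](Br)CC[C@]2(C)[C@@H]1CCC(C)=O | target

**Step count and risks**

Total step count: 17. Longest linear sequence: 15 steps (steps 1–6 and 9–17, from geranyl acetate).

The three steps most likely to fail: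

Step 9. The cycloaddition may run with weak facial discrimination, because the remote bromide acts only through a conformational bias of the diene half-chair, or the acid-sensitive diene may oligomerize before the hindered trisubstituted dienophile reacts. The fallback moves face control to a chiral auxiliary on the dienophile; it sets out from 12 (and uses 8) and comes back at 13. Pinnick oxidation of 12 (NaClO2, NaH2PO4, 2-methylbut-2-ene, t-BuOH/H2O) gives (2E)-4-ethoxy-3-methyl-4-oxobut-2-enoic acid F1. Its mixed pivalic anhydride (t-BuCOCl, Et3N, THF) acylates (4S)-4-benzyl-1,3-oxazolidin-2-one in the presence of LiCl to give the imide ethyl (2E)-4-[(4S)-4-benzyl-2-oxo-1,3-oxazolidin-3-yl]-2-methyl-4-oxobut-2-enoate F2. Et2AlCl (CH2Cl2, −78 °C) chelates this imide in its s-cis form, which is a much more reactive dienophile and, by the chelate model, is open only on the Si face of C9, the face that 13 requires. With diene 8 the endo cycloadduct, the imide ethyl (1S,2S,6S,8aR)-1-{[(4S)-4-benzyl-2-oxo-1,3-oxazolidin-3-yl]carbonyl}-6-bromo-2,5,5,8a-tetramethyl-1,2,3,5,6,7,8,8a-octahydronaphthalene-2-carboxylate F3, should then form with auxiliary and substrate bias matched. LiBH4/H2O (Et2O, 0 °C) removes the auxiliary reductively, leaving the hindered C8 ester, to give the hydroxymethyl ester ethyl (1S,2S,6S,8aR)-6-bromo-1-(hydroxymethyl)-2,5,5,8a-tetramethyl-1,2,3,5,6,7,8,8a-octahydronaphthalene-2-carboxylate F4, and Dess–Martin oxidation returns to 13.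

Step 12. Hydrogen delivery to the C5 radical may occur from the β face, because the axial C9 chain crowds the α face, which would give the cis ring fusion. The fallback replaces the radical step by a hydroxyl-directed hydrogenation; it sets out from 13 and comes back at 17. NaBH4 (MeOH, 0 °C) reduces the formyl group of 13 to the hydroxymethyl ester F4. The α-oriented CH2OH on C9 then directs [Ir(cod)(PCy3)(py)]PF6/H2 (CH2Cl2, rt) to the α face of C5=C6, giving the trans-fused alcohol ethyl (1S,2S,4aR,6S,8aS)-6-bromo-1-(hydroxymethyl)-2,5,5,8a-tetramethyldecahydronaphthalene-2-carboxylate F5. Dess–Martin oxidation gives the trans-fused formyl ester ethyl (1S,2S,4aR,6S,8aS)-6-bromo-1-formyl-2,5,5,8a-tetramethyldecahydronaphthalene-2-carboxylate F6. The Horner–Wadsworth–Emmons reaction with 14 (NaH, THF) gives the trans-fused enone ethyl (1S,2S,4aR,6S,8aS)-6-bromo-2,5,5,8a-tetramethyl-1-[(1E)-3-oxobut-1-en-1-yl]decahydronaphthalene-2-carboxylate F7, and hydrogenation as in step 11 gives 17.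

Step 3. After ionization of the dibromide, bromonium transfer between alkenes may erode the enantiopurity, or proton loss may occur before ring closure. The fallback gives up the stereospecific entry for a racemic cyclization followed by separation of enantiomers; it sets out from 1 and comes back at 5. Direct bromonium cyclization of 1 with [Et2SBr][SbCl5Br] (MeNO2, −25 °C) gives 4 as the racemate, that is together with its enantiomer [(1S,5R)-5-bromo-2,6,6-trimethylcyclohex-2-en-1-yl]methyl acetate F8. Methanolysis as in step 4 gives 5 together with the enantiomeric alcohol [(1S,5R)-5-bromo-2,6,6-trimethylcyclohex-2-en-1-yl]methanol F9. Preparative chromatography on a chiral stationary phase (amylose tris(3,5-dimethylphenylcarbamate)) separates the two, and 5 goes on to step 5.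

**Further compounds**

F1 | step 9 | (2E)-4-ethoxy-3-methyl-4-oxobut-2-enoic acid | CCOC(=O)/C(C)=C/C(=O)O
F2 | step 9 | ethyl (2E)-4-[(4S)-4-benzyl-2-oxo-1,3-oxazolidin-3-yl]-2-methyl-4-oxobut-2-enoate | CCOC(=O)/C(C)=C/C(=O)N1[C@@H](Cc2ccccc2)COC1=O
F3 | step 9 | ethyl (1S,2S,6S,8aR)-1-{[(4S)-4-benzyl-2-oxo-1,3-oxazolidin-3-yl]carbonyl}-6-bromo-2,5,5,8a-tetramethyl-1,2,3,5,6,7,8,8a-octahydronaphthalene-2-carboxylate | CCOC(=O)[C@@]1(C)CC=C2C(C)(C)[C@@H](Br)CC[C@]2(C)[C@@H]1C(=O)N3[C@@H](Cc4ccccc4)COC3=O
F4 | step 9 | ethyl (1S,2S,6S,8aR)-6-bromo-1-(hydroxymethyl)-2,5,5,8a-tetramethyl-1,2,3,5,6,7,8,8a-octahydronaphthalene-2-carboxylate | CCOC(=O)[C@@]1(C)CC=C2C(C)(C)[C@@H](Br)CC[C@]2(C)[C@@H]1CO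
F5 | step 12 | ethyl (1S,2S,4aR,6S,8aS)-6-bromo-1-(hydroxymethyl)-2,5,5,8a-tetramethyldecahydronaphthalene-2-carboxylate | CCOC(=O)[C@@]1(C)CC[C@H]2C(C)(C)[C@@H](Br)CC[C@]2(C)[C@@H]1CO
F6 | step 12 | ethyl (1S,2S,4aR,6S,8aS)-6-bromo-1-formyl-2,5,5,8a-tetramethyldecahydronaphthalene-2-carboxylate | CCOC(=O)[C@@]1(C)CC[C@H]2C(C)(C)[C@@H](Br)CC[C@]2(C)[C@@H]1C=O
F7 | step 12 | ethyl (1S,2S,4aR,6S,8aS)-6-bromo-2,5,5,8a-tetramethyl-1-[(1E)-3-oxobut-1-en-1-yl]decahydronaphthalene-2-carboxylate | CCOC(=O)[C@@]1(C)CC[C@H]2C(C)(C)[C@@H](Br)CC[C@]2(C)[C@@H]1/C=C/C(C)=O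
F8 | step 3 | [(1S,5R)-5-bromo-2,6,6-trimethylcyclohex-2-en-1-yl]methyl acetate | CC(=O)OC[C@H]1C(C)=CC[C@@H](Br)C1(C)C
F9 | step 3 | [(1S,5R)-5-bromo-2,6,6-trimethylcyclohex-2-en-1-yl]methanol | OC[C@H]1C(C)=CC[C@@H](Br)C1(C)C
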